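**Plan**

Numbering: quinone ring C1 (carbonyl between the methoxy carbon and the chain carbon), C2 (OMe), C4 (second carbonyl), C6 (chain); chain C1' (on C6) to C15' (CO2H).
Retrosynthesis: the C1 oxygen is removed to give a 3-methoxy-5-alkylphenol (its OH is the C4 oxygen), which goes back to the dimethyl ether; C3'–C6' is then unsaturated to a 1,3-diyne and the chain is cut at C4'–C5' (sp–sp) and at C1'–C2' (benzyl–propargyl).
Enabling feature: C1'–C14' are fourteen plain CH2 groups between ring carbon C6 and the carboxyl carbon C15', so C3'–C6' can be carried as a conjugated diyne and erased by hydrogenation.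
Forward: C1'–C2' by propargylation of the benzyl bromide, bromine onto C4', C4'–C5' by copper-catalysed bromoalkyne–alkyne coupling with undec-10-ynoic acid, hydrogenation, mono-demethylation, oxidation of the arene to the quinone. No ring is built; the carbocycle is bought as the arene.
Stereochemistry: none is needed; the target has no stereocentre and no stereodefined double bond.

Key step: step 3

**Route**

Step 1
Reactants: 1 3,5-dimethoxybenzyl bromide; 2 1-(trimethylsilyl)propyne
Product: 4 [4-(3,5-dimethoxyphenyl)but-1-yn-1-yl]trimethylsilane, via 3-lithio-1-(trimethylsilyl)propyne 3 (not isolated)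
Conditions: 2 (1.3 equiv), n-BuLi (1.2 equiv), THF, −78 °C; then 1, −78 °C to rt
Reagents that add atoms: none
Why: Deprotonation of the propargylic methyl group gives the silyl-stabilised propargyllithium 3, which should displace the benzylic bromide by SN2 alkylation through its CH2 terminus (Corey–Kirst propargylation), because the Me3Si group disfavours the allenyl mode.

Step 2
Reactants: 4 [4-(3,5-dimethoxyphenyl)but-1-yn-1-yl]trimethylsilane
Product: 5 1-(4-bromobut-3-yn-1-yl)-3,5-dimethoxybenzene
Conditions: NBS (1.15 equiv), AgNO3 (10 mol%), acetone, rt, dark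
Reagents that add atoms: N-bromosuccinimide, O=C1CCC(=O)N1Br
Why: This is a silver-catalysed desilylative bromination, in which AgNO3 converts the C–Si bond into a silver acetylide that NBS should brominate much faster than it attacks the neutral dimethoxyarene in acetone.

Step 3
Reactants: 5 1-(4-bromobut-3-yn-1-yl)-3,5-dimethoxybenzene; 6 undec-10-ynoic acid
Product: 7 15-(3,5-dimethoxyphenyl)pentadeca-10,12-diynoic acid
Conditions: CuCl (5 mol%), NH2OH·HCl (0.2 equiv), n-BuNH2, H2O/MeOH, 0 °C to rt, 5 added slowly to 6 (1.3 equiv); then 1 M HCl
Reagents that add atoms: none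
Why: n-Butylamine holds 6 in solution as its carboxylate and lets its terminal C–H form an acetylide of monovalent copper; oxidative addition of the C–Br bond of 5 gives a bis(alkynyl) species of trivalent copper, and reductive elimination joins C4' to C5' and returns CuCl. The closest known reaction type is the Cadiot–Chodkiewicz coupling of a 1-bromoalkyne with a terminal alkyne, long practised on ω-alkynoic acids as their amine salts. No ring closes and no stereocentre is created. The step needs heterocoupling over both homocouplings: only 5 carries bromine, so the two alkynes have fixed and opposite roles; NH2OH·HCl keeps copper monovalent so that oxidative dimerisation of 6 is suppressed; slow addition of 5 to an excess of 6 limits reductive dimerisation of the bromoalkyne. The dimethoxyarene and the carboxylate should be spectators under these mild basic conditions.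

Step 4
Reactants: 7 15-(3,5-dimethoxyphenyl)pentadeca-10,12-diynoic acid
Product: 8 15-(3,5-dimethoxyphenyl)pentadecanoic acid
Conditions: H2 (1 atm), 10% Pd/C, EtOAc/MeOH, rt
Reagents that add atoms: none
Why: Heterogeneous catalytic hydrogenation should add four equivalents of H2 across the conjugated diyne, while the arene, the aryl ethers and the acid are inert at this pressure and temperature.

Step 5
Reactants: 8 15-(3,5-dimethoxyphenyl)pentadecanoic acid
Product: 9 15-(3-hydroxy-5-methoxyphenyl)pentadecanoic acid
Conditions: NaSEt (4 equiv), DMF, 140 °C; then 1 M HCl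
Reagents that add atoms: none
Why: In this thiolate demethylation (Feutrill–Mirrington conditions) ethanethiolate attacks one O-methyl carbon by SN2, and the reaction should stop at the mono-phenol because the phenoxide formed makes the second aryloxide a far poorer leaving group; the carboxylate is inert.

Step 6
Reactants: 9 15-(3-hydroxy-5-methoxyphenyl)pentadecanoic acid
Product: 10 15-(5-methoxy-3,6-dioxocyclohexa-1,4-dien-1-yl)pentadecanoic acid
Conditions: K2[ON(SO3)2] (2.5 equiv), aq. KH2PO4, acetone/H2O, rt
Reagents that add atoms: potassium nitrosodisulfonate (Fremy's salt), [K+].[K+].[O]N(S(=O)(=O)[O-])S(=O)(=O)[O-]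
Why: In the Teuber oxidation one nitrosodisulfonate radical abstracts the phenolic hydrogen, a second adds at the free para carbon (between the chain-bearing and the methoxy-bearing carbons), and loss of imidodisulfonate should give the para-quinone, para attack being the normal course when that position is unsubstituted.

**Compound list**

1 | 3,5-dimethoxybenzyl bromide | COc1cc(CBr)cc(OC)c1 | starting material
2 | 1-(trimethylsilyl)propyne | CC#C[Si](C)(C)C | starting material
3 | 3-lithio-1-(trimethylsilyl)propyne | [Li]CC#C[Si](C)(C)C | intermediate (not isolated)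
4 | [4-(3,5-dimethoxyphenyl)but-1-yn-1-yl]trimethylsilane | COc1cc(CCC#C[Si](C)(C)C)cc(OC)c1 | intermediate
5 | 1-(4-bromobut-3-yn-1-yl)-3,5-dimethoxybenzene | COc1cc(CCC#CBr)cc(OC)c1 | intermediate
6 | undec-10-ynoic acid | C#CCCCCCCCCC(=O)O | starting material
7 | 15-(3,5-dimethoxyphenyl)pentadeca-10,12-diynoic acid | COc1cc(CCC#CC#CCCCCCCCCC(=O)O)cc(OC)c1 | intermediate
8 | 15-(3,5-dimethoxyphenyl)pentadecanoic acid | COc1cc(CCCCCCCCCCCCCCC(=O)O)cc(OC)c1 | intermediate
9 | 15-(3-hydroxy-5-methoxyphenyl)pentadecanoic acid | COc1cc(O)cc(CCCCCCCCCCCCCCC(=O)O)c1 | intermediate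
10 | 15-(5-methoxy-3,6-dioxocyclohexa-1,4-dien-1-yl)pentadecanoic acid | COC1=CC(=O)C=C(CCCCCCCCCCCCCCC(=O)O)C1=O | target

**Count and risks**

Total steps: 6. Longest linear sequence: 6 steps (1 → 4 → 5 → 7 → 8 → 9 → 10); 2 and 6 enter as purchased materials.

Steps most likely to fail:

Step 2. The risk is electrophilic bromination of the electron-rich dimethoxyarene ring competing with the silver-mediated exchange of silicon for bromine at the alkyne. The fallback sets out from 4 and returns at 5. Compound 4 is desilylated with K2CO3 in MeOH to 1-(but-3-yn-1-yl)-3,5-dimethoxybenzene F1. n-BuLi in THF at −78 °C converts it into lithium 4-(3,5-dimethoxyphenyl)but-1-yn-1-ide F2, which is quenched at −78 °C with 1,2-dibromo-1,1,2,2-tetrachloroethane to give 5. The acetylide anion is then the only nucleophile offered to a mild bromine donor, and neither silver salt nor NBS is present.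

Step 6. The risk is attack of the second nitrosodisulfonate radical ortho rather than para to the aryloxyl oxygen, or slow oxidation of the amphiphilic acid in the aqueous medium followed by decay of the base-sensitive methoxyquinone. The fallback sets out from 8 and returns at 10, bypassing steps 5 and 6 by placing the fourth oxygen explicitly. Duff formylation of 8 (hexamethylenetetramine, CF3CO2H, 80 °C; then aq. HCl) para to one methoxy group should give 15-(2-formyl-3,5-dimethoxyphenyl)pentadecanoic acid F3. Baeyer–Villiger oxidation with mCPBA in CH2Cl2 gives the aryl formate 15-[2-(formyloxy)-3,5-dimethoxyphenyl]pentadecanoic acid F4. Hydrolysis (aq. NaOH, MeOH; then HCl) gives 15-(2-hydroxy-3,5-dimethoxyphenyl)pentadecanoic acid F5. (NH4)2Ce(NO3)6 in MeCN/H2O at 0 °C oxidises this para-methoxyphenol to 10 with loss of methanol, so the substitution pattern fixes the position of both carbonyl groups.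

Step 3. The risk is reductive dimerisation of the bromoalkyne and oxidative dimerisation of 6 outrunning the heterocoupling, or poor contact between lipophilic 5 and the aqueous carboxylate. The fallback sets out from 1 and returns at 8, building the tether by olefin cross-metathesis instead of alkyne coupling. Pent-4-en-1-ylmagnesium bromide F6 (from 5-bromopent-1-ene and Mg in THF) is coupled with 1 under Li2CuCl4 catalysis to give 1-(hex-5-en-1-yl)-3,5-dimethoxybenzene F7. Cross-metathesis of F7 with an excess of undec-10-enoic acid, using the second-generation Grubbs catalyst (H2IMes)(PCy3)Cl2Ru=CHPh in CH2Cl2 at 40 °C, should give (E)-15-(3,5-dimethoxyphenyl)pentadec-10-enoic acid F8; the E isomer is expected to predominate and the geometry is irrelevant. H2 over 10% Pd/C as in step 4 then gives 8.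

**Further compounds**

F1 | step 2 | 1-(but-3-yn-1-yl)-3,5-dimethoxybenzene | COc1cc(CCC#C)cc(OC)c1
F2 | step 2 | lithium 4-(3,5-dimethoxyphenyl)but-1-yn-1-ide | [Li]C#CCCc1cc(OC)cc(OC)c1
F3 | step 6 | 15-(2-formyl-3,5-dimethoxyphenyl)pentadecanoic acid | COc1cc(OC)c(C=O)c(CCCCCCCCCCCCCCC(=O)O)c1
F4 | step 6 | 15-[2-(formyloxy)-3,5-dimethoxyphenyl]pentadecanoic acid | COc1cc(OC)c(OC=O)c(CCCCCCCCCCCCCCC(=O)O)c1
F5 | step 6 | 15-(2-hydroxy-3,5-dimethoxyphenyl)pentadecanoic acid | COc1cc(OC)c(O)c(CCCCCCCCCCCCCCC(=O)O)c1
F6 | step 3 | pent-4-en-1-ylmagnesium bromide | C=CCCC[Mg]Br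
F7 | step 3 | 1-(hex-5-en-1-yl)-3,5-dimethoxybenzene | COc1cc(CCCCC=C)cc(OC)c1
F8 | step 3 | (E)-15-(3,5-dimethoxyphenyl)pentadec-10-enoic acid | COc1cc(CCCC/C=C/CCCCCCCCC(=O)O)cc(OC)c1
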